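**Plan**
- Retrosynthesis: the anisoyl group on the C6 oxygen and the C8/C9 epoxide oxygen are removed first. The C8 methyl and the C8=C9 unsaturation are then traced back to a plain C6 ketone. The cyclopentane is opened at C4–C5 together with removal of the C1 methyl (one operation), and the C1–C2 bond to the side chain is cut last.
- Forward: the seven-membered ring is bought as cycloheptane-1,3-dione and the 4-methyl-3-oxopentyl chain is attached at C1 by a Stork–Danheiser sequence. The five-membered ring (C1–C5) is closed in the key step, and the seven-membered ring is then methylated, unsaturated, reduced, acylated and epoxidised.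
- Enabling feature: C1 (quaternary, methyl), C5 (ring-fusion CH) and C4 (tertiary isopropyl carbinol) are contiguous on the cyclopentane, and C5 is bonded to C6 of the seven-membered ring. With C6 as a ketone, its β-carbon carries the methyl and its α-carbon the carbinol, which is what a methyl conjugate addition followed by an aldol closure leaves behind.
- Stereochemistry: C1 comes from a chiral copper–phosphoramidite catalyst, and C5 and C4 are relayed from C1 through a chelated, reversible aldol. C6 is set by hydride delivery from the C4 hydroxyl, and C8/C9 by epoxidation anti to the angular methyl.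

Key step: step 4

Remark: atoms are numbered as in the target (C1 angular-methyl carbon, C2, C3, C4 carbinol carbon, C5 ring-fusion CH, C6 oxygenated carbon, C7, C8 and C9 the later epoxide carbons, C10) and β is the face of the C1 methyl group. L* is the biphenyl-2,2'-diol phosphoramidite of bis[1-(naphthalen-2-yl)ethyl]amine, used as the antipode that sends methyl to the Re face of C1 (both antipodes are accessible).

**Step 1**
Reactants: 1 4-methylpent-1-en-3-one
Product: 3 2-(2-bromoethyl)-5,5-dimethyl-2-(propan-2-yl)-1,3-dioxane, via 1-bromo-4-methylpentan-3-one 2 (not isolated)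
Conditions: HBr (g), CH2Cl2, 0 °C; then 2,2-dimethylpropane-1,3-diol, HC(OEt)3, TsOH·H2O (cat.), rt
Reagents that add atoms: hydrogen bromide, Br; 2,2-dimethylpropane-1,3-diol, OCC(C)(C)CO
Why: Conjugate hydrobromination of the vinyl ketone gives the β-bromo ketone, and acid-catalysed ketalisation with the 1,3-diol, driven by the orthoformate as water scavenger, gives a dioxane of the type known to support a stable Grignard reagent; no stereocentre is formed.

**Step 2**
Reactants: 4 cycloheptane-1,3-dione
Product: 5 3-ethoxycyclohept-2-en-1-one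
Conditions: EtOH, TsOH·H2O (cat.), toluene, reflux, Dean–Stark trap
Reagents that add atoms: ethanol, CCO
Why: Acid-catalysed O-alkylation of the cyclic 1,3-dione with azeotropic removal of water is the standard vinylogous ester formation; no stereocentre is formed.

**Step 3**
Reactants: 3 2-(2-bromoethyl)-5,5-dimethyl-2-(propan-2-yl)-1,3-dioxane; 5 3-ethoxycyclohept-2-en-1-one
Product: 9 3-(4-methyl-3-oxopentyl)cyclohept-2-en-1-one, via Grignard reagent 6 (not isolated), via tertiary allylic alcohol 7 (not isolated), via ketal enone 8 (not isolated)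
Conditions: Mg, THF, 25–35 °C; then 5, THF, 0 °C to rt; then 2 M aq. HCl, THF, rt
Reagents that add atoms: water, O
Why: In this Stork–Danheiser sequence the Grignard reagent adds 1,2 to the vinylogous ester carbonyl, and aqueous acid then hydrolyses the enol ether with loss of water from the tertiary carbinol and cleaves the dioxane, so the racemic centre of 7 disappears and 9 is achiral.

**Step 4**
Reactants: 9 3-(4-methyl-3-oxopentyl)cyclohept-2-en-1-one; 10 trimethylaluminium
Product: 13 4β-hydroxy-1β-methyl-4α-(propan-2-yl)-5αH-perhydroazulen-6-one (1S,4R,5R; trans-fused), via aluminium enolate 11 (not isolated), via aluminium aldolate 12 (not isolated)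
Conditions: copper thiophene-2-carboxylate (CuTC, 5 mol %), L* (10 mol %), AlMe3 (2.5 equiv), Et2O, −30 °C, then 0 °C; aq. potassium sodium tartrate
Reagents that add atoms: none
Why: Proposed new method: AlMe3 hands a methyl group to the ligand-bound monovalent copper centre, the resulting methylcopper species binds the enone and transfers methyl to the Re face of C1, and the dimethylaluminium enolate 11 is released with its double bond fixed at C5=C6. The closest known reactions are the copper-catalysed enantioselective addition of trialkylaluminium reagents to 3-substituted cycloalkenones with capture of the aluminium enolate by aldehydes, and the conjugate addition–aldol cyclisation of keto-enones with organozinc reagents; what is new is the intramolecular capture of the aluminium enolate by a ketone. The cyclopentane closes by 5-(enolexo)-exo-trig attack of C5 on the aluminium-activated C4 carbonyl through a six-membered chelate in which O4 and O6 share the metal. C1 is set by the chiral ligand alone, since 9 is achiral; C5 and C4 follow from C1 because the chelate holds O4 cis to C6 on the new ring, and only the trans-fused arrangement then keeps the isopropyl group anti to the angular methyl. The step needs 1,4- rather than 1,2-transfer of methyl and survival of the side-chain ketone, which ligand-accelerated copper catalysis in Et2O at −30 °C and the hindered isopropyl ketone should provide. It also needs the aldol to end on one diastereomer, which warming to 0 °C before the quench should secure by letting the reversible aluminium aldolate settle as the chelated trans-fused isomer 12.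

**Step 5**
Reactants: 13 4β-hydroxy-1β-methyl-4α-(propan-2-yl)-5αH-perhydroazulen-6-one
Product: 14 1β-methyl-4α-(propan-2-yl)-4β,6-bis(trimethylsilyloxy)-5αH-perhydroazul-6-ene
Conditions: TMSOTf (3 equiv), Et3N (5 equiv), CH2Cl2, −78 to 0 °C
Reagents that add atoms: trimethylsilyl trifluoromethanesulfonate, C[Si](C)(C)OS(=O)(=O)C(F)(F)F
Why: Silylation caps the tertiary alcohol, which blocks retro-aldol cleavage in the basic steps that follow, and soft enolisation gives the silyl enol ether on the C7 side because C5–H lies between two fully substituted carbons; no stereocentre changes.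

**Step 6**
Reactants: 14 1β-methyl-4α-(propan-2-yl)-4β,6-bis(trimethylsilyloxy)-5αH-perhydroazul-6-ene
Product: 15 1β-methyl-4α-(propan-2-yl)-4β-(trimethylsilyloxy)-5αH-perhydroazul-7-en-6-one
Conditions: Pd(OAc)2 (1.1 equiv), MeCN, rt
Reagents that add atoms: none
Why: In this Saegusa–Ito oxidation the silyl enol ether passes to a palladium enolate and β-hydride elimination from C8 gives the C7=C8 enone while divalent palladium is reduced to zerovalent palladium; C5 is untouched because the enol ether is regiodefined.

**Step 7**
Reactants: 15 1β-methyl-4α-(propan-2-yl)-4β-(trimethylsilyloxy)-5αH-perhydroazul-7-en-6-one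
Product: 16 1β,8-dimethyl-4α-(propan-2-yl)-4β,6-bis(trimethylsilyloxy)-5αH-perhydroazul-6-ene (C8 epimers)
Conditions: MeMgBr (1.5 equiv), CuBr·SMe2 (10 mol %), TMSCl (2 equiv), THF, −78 °C; then Et3N, aq. NaHCO3
Reagents that add atoms: methylmagnesium bromide, C[Mg]Br; chlorotrimethylsilane, C[Si](C)(C)Cl
Why: TMSCl-accelerated copper-catalysed conjugate addition places the methyl group on C8 and traps the enolate as the C6=C7 silyl enol ether; the new C8 centre is formed without control and is removed in step 8.

**Step 8**
Reactants: 16 1β,8-dimethyl-4α-(propan-2-yl)-4β,6-bis(trimethylsilyloxy)-5αH-perhydroazul-6-ene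
Product: 17 1β,8-dimethyl-4α-(propan-2-yl)-4β-(trimethylsilyloxy)-5αH-perhydroazul-7-en-6-one
Conditions: Pd(OAc)2 (1.1 equiv), MeCN, rt to 40 °C
Reagents that add atoms: none
Why: A second Saegusa–Ito oxidation removes the C8 hydrogen through the palladium enolate and returns the enone, now β-methylated, so the uncontrolled C8 centre of 16 becomes trigonal.

**Step 9**
Reactants: 17 1β,8-dimethyl-4α-(propan-2-yl)-4β-(trimethylsilyloxy)-5αH-perhydroazul-7-en-6-one
Product: 20 4β-hydroxy-1β,8-dimethyl-4α-(propan-2-yl)-5αH-perhydroazul-8-en-6-one, via potassium dienolate 18 (not isolated), via silylated unconjugated enone 19 (not isolated)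
Conditions: KOtBu (3 equiv), THF, −20 to 0 °C; cannulate into AcOH/THF, −78 °C; then Bu4NF (1.5 equiv), 0 °C
Reagents that add atoms: none
Why: Deconjugation by kinetic protonation should work because equilibrating base gives the endocyclic extended dienolate 18 (C5–H is too shielded to compete), inverse quench with acetic acid protonates it at the α-carbon C7 to leave the C8=C9 alkene, and acetic acid-buffered fluoride then removes the silyl ether without free base that could move the double bond back; no stereocentre changes.

**Step 10**
Reactants: 20 4β-hydroxy-1β,8-dimethyl-4α-(propan-2-yl)-5αH-perhydroazul-8-en-6-one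
Product: 21 1β,8-dimethyl-4α-(propan-2-yl)-5αH-perhydroazul-8-ene-4β,6α-diol (1R,4R,5S,6S)
Conditions: Me4NBH(OAc)3 (5 equiv), MeCN/AcOH 1:1, −30 to 0 °C; aq. potassium sodium tartrate
Reagents that add atoms: none
Why: In this Evans–Saksena directed reduction the 4β-hydroxyl exchanges onto boron and delivers hydride intramolecularly to the β face of C6, the face on which O4 lies, so the new hydroxyl is 6α (equatorial, anti to O4), while the mild reagent leaves the alkene alone.

**Step 11**
Reactants: 21 1β,8-dimethyl-4α-(propan-2-yl)-5αH-perhydroazul-8-ene-4β,6α-diol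
Product: 22 4β-hydroxy-1β,8-dimethyl-4α-(propan-2-yl)-5αH-perhydroazul-8-en-6α-yl 4-methoxybenzoate
Conditions: 4-methoxybenzoyl chloride (1.5 equiv), DMAP (0.2 equiv), Et3N, CH2Cl2, 0 °C to rt
Reagents that add atoms: 4-methoxybenzoyl chloride, COc1ccc(cc1)C(Cl)=O
Why: DMAP-catalysed acylation esterifies the secondary C6 alcohol, while the tertiary C4 alcohol flanked by isopropyl and the ring fusion should not react, and C6 keeps its configuration because its C–O bond is not broken.

**Step 12**
Reactants: 22 4β-hydroxy-1β,8-dimethyl-4α-(propan-2-yl)-5αH-perhydroazul-8-en-6α-yl 4-methoxybenzoate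
Product: 23 8α,9α-epoxy-4β-hydroxy-1β,8-dimethyl-4α-(propan-2-yl)-5αH-perhydroazulen-6α-yl 4-methoxybenzoate (1R,4R,5S,6S,8R,9S; CNP0235939.1)
Conditions: mCPBA (1.2 equiv), NaHCO3, CH2Cl2, 0 °C
Reagents that add atoms: 3-chloroperoxybenzoic acid, OOC(=O)c1cccc(Cl)c1
Why: Prilezhaev epoxidation of the trisubstituted alkene should occur on the α face because the axial C1 methyl shields the β face at C9 in the chair-like cycloheptene, which sets C8 and C9 with the oxygen anti to that methyl, and the bicarbonate buffer guards against acid-promoted transannular opening by the C4 hydroxyl.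

**Compound list**
1 | 4-methylpent-1-en-3-one | CC(C)C(=O)C=C | starting material
2 | 1-bromo-4-methylpentan-3-one | CC(C)C(=O)CCBr | intermediate
3 | 2-(2-bromoethyl)-5,5-dimethyl-2-(propan-2-yl)-1,3-dioxane | CC(C)C1(CCBr)OCC(C)(C)CO1 | intermediate
4 | cycloheptane-1,3-dione | O=C1CCCCC(=O)C1 | starting material
5 | 3-ethoxycyclohept-2-en-1-one | CCOC1=CC(=O)CCCC1 | intermediate
6 | {2-[5,5-dimethyl-2-(propan-2-yl)-1,3-dioxan-2-yl]ethyl}magnesium bromide | CC(C)C1(CC[Mg]Br)OCC(C)(C)CO1 | intermediate
7 | 1-{2-[5,5-dimethyl-2-(propan-2-yl)-1,3-dioxan-2-yl]ethyl}-3-ethoxycyclohept-2-en-1-ol (racemic) | CCOC1=CC(O)(CCC2(C(C)C)OCC(C)(C)CO2)CCCC1 | intermediate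
8 | 3-{2-[5,5-dimethyl-2-(propan-2-yl)-1,3-dioxan-2-yl]ethyl}cyclohept-2-en-1-one | O=C1C=C(CCC2(C(C)C)OCC(C)(C)CO2)CCCC1 | intermediate
9 | 3-(4-methyl-3-oxopentyl)cyclohept-2-en-1-one | CC(C)C(=O)CCC1=CC(=O)CCCC1 | intermediate
10 | trimethylaluminium | C[Al](C)C | starting material
11 | dimethylaluminium enolate (C5=C6) of 3-methyl-3-(4-methyl-3-oxopentyl)cycloheptanone, C1 set | C[Al](C)OC1=C[C@](C)(CCC(=O)C(C)C)CCCC1 | intermediate
12 | dimethylaluminium 4-alkoxide (aldolate) of 13, chelated to the C6 carbonyl | O=C1CCCC[C@@]2(C)CC[C@@](O[Al](C)C)(C(C)C)[C@H]12 | intermediate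
13 | 4β-hydroxy-1β-methyl-4α-(propan-2-yl)-5αH-perhydroazulen-6-one (1S,4R,5R) | O=C1CCCC[C@@]2(C)CC[C@@](O)(C(C)C)[C@H]12 | intermediate
14 | 1β-methyl-4α-(propan-2-yl)-4β,6-bis(trimethylsilyloxy)-5αH-perhydroazul-6-ene | C[Si](C)(C)OC1=CCCC[C@@]2(C)CC[C@@](O[Si](C)(C)C)(C(C)C)[C@H]12 | intermediate
15 | 1β-methyl-4α-(propan-2-yl)-4β-(trimethylsilyloxy)-5αH-perhydroazul-7-en-6-one | O=C1C=CCC[C@@]2(C)CC[C@@](O[Si](C)(C)C)(C(C)C)[C@H]12 | intermediate
16 | 1β,8-dimethyl-4α-(propan-2-yl)-4β,6-bis(trimethylsilyloxy)-5αH-perhydroazul-6-ene (C8 epimers) | C[Si](C)(C)OC1=CC(C)CC[C@@]2(C)CC[C@@](O[Si](C)(C)C)(C(C)C)[C@H]12 | intermediate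
17 | 1β,8-dimethyl-4α-(propan-2-yl)-4β-(trimethylsilyloxy)-5αH-perhydroazul-7-en-6-one | O=C1C=C(C)CC[C@@]2(C)CC[C@@](O[Si](C)(C)C)(C(C)C)[C@H]12 | intermediate
18 | potassium 6-oxido-6,8-diene (extended dienolate of 17) | [K+].[O-]C1=CC(C)=CC[C@@]2(C)CC[C@@](O[Si](C)(C)C)(C(C)C)[C@H]12 | intermediate
19 | 1β,8-dimethyl-4α-(propan-2-yl)-4β-(trimethylsilyloxy)-5αH-perhydroazul-8-en-6-one | O=C1CC(C)=CC[C@@]2(C)CC[C@@](O[Si](C)(C)C)(C(C)C)[C@H]12 | intermediate
20 | 4β-hydroxy-1β,8-dimethyl-4α-(propan-2-yl)-5αH-perhydroazul-8-en-6-one | O=C1CC(C)=CC[C@@]2(C)CC[C@@](O)(C(C)C)[C@H]12 | intermediate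
21 | 1β,8-dimethyl-4α-(propan-2-yl)-5αH-perhydroazul-8-ene-4β,6α-diol (1R,4R,5S,6S) | O[C@H]1CC(C)=CC[C@@]2(C)CC[C@@](O)(C(C)C)[C@H]12 | intermediate
22 | 4β-hydroxy-1β,8-dimethyl-4α-(propan-2-yl)-5αH-perhydroazul-8-en-6α-yl 4-methoxybenzoate | COc1ccc(C(=O)O[C@H]2CC(C)=CC[C@@]3(C)CC[C@@](O)(C(C)C)[C@H]23)cc1 | intermediate
23 | 8α,9α-epoxy-4β-hydroxy-1β,8-dimethyl-4α-(propan-2-yl)-5αH-perhydroazulen-6α-yl 4-methoxybenzoate (1R,4R,5S,6S,8R,9S) | COc1ccc(C(=O)O[C@H]2C[C@@]3(C)O[C@H]3C[C@@]3(C)CC[C@@](O)(C(C)C)[C@H]23)cc1 | target

**Step count**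
Total: 12 steps. Longest linear sequence: 11 steps (steps 1 and 3–12, or steps 2–12).

**Steps most likely to fail**

Step 4. The aluminium enolate may not close cleanly onto the hindered isopropyl ketone, the closure may give more than one ring-fusion isomer, or AlMe3 may add to the side-chain carbonyl.

Step 9. Protonation of the dienolate may be unselective, or the unconjugated enone may slip back into conjugation during quench and desilylation. The double-bond position would then be fixed by trapping and reduction. The fallback sets out from 17: KOtBu followed by Ac2O would give the 6-acetoxy-6,8-diene (dienyl acetate) F1. NaBH4 in EtOH at 0 °C would release the dienolate, protonate it at C7 and reduce the unconjugated ketone as it forms, giving the 4β-silyloxy perhydroazul-8-en-6-ol (C6 epimers) F2. Dess–Martin periodinane with NaHCO3 would return the ketone under neutral conditions, coming back to the route at 19, which is desilylated with buffered fluoride as in step 9.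

Step 10. Exchange of the hindered tertiary hydroxyl onto boron may be too slow, so that reduction stalls or the double bond migrates in acetic acid before hydride is delivered. Hydride delivery would then be replaced by electron transfer. The fallback sets out from 20: SmI2 in THF/MeOH at 0 °C would form the ketyl chelated to O4, and protonation should leave the more stable equatorial 6α-alcohol, coming back to the route at 21 (no new compound, F0).

**Further compounds**
F1 | step 9 | 6-acetoxy-6,8-diene (dienyl acetate) of 17 | CC(=O)OC1=CC(C)=CC[C@@]2(C)CC[C@@](O[Si](C)(C)C)(C(C)C)[C@H]12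
F2 | step 9 | 1β,8-dimethyl-4α-(propan-2-yl)-4β-(trimethylsilyloxy)-5αH-perhydroazul-8-en-6-ol (C6 epimers) | OC1CC(C)=CC[C@@]2(C)CC[C@@](O[Si](C)(C)C)(C(C)C)[C@H]12
F0 | step 10 | none | none
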